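**Two readings.** At 2.5 min and at 50 min the flask is read for its product excess, and at 50 min also for its conversion.

| setting | west | south | north | flask |
|---|---|---|---|---|
| left-handed substrate | 0.85 M | 0.85 M | 0.85 M | 0.85 M |
| right-handed substrate | 0.85 M | 0.85 M | 0.85 M | 0.85 M |
| partner | 0.51 M | 0.51 M | 0.77 M | 0.510 M |
| protic impurity | 0.028 M | 0.064 M | 0.0425 M | 0.0425 M |
| free catalyst | 8.5 mM | 8.5 mM | 8.5 mM | 8.5 mM |
| remark | run made earlier | run made earlier | run made earlier |  |
| time |  |  |  | 50 min |

| run | time / min | left-handed product / % | right-handed product / % | left-handed substrate / % |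
|---|---|---|---|---|
| west | 5.00 | 0.4 | 1.9 | 46.6 |
| west | 15.0 | 5.8 | 4.0 | 43.8 |
| west | 30.0 | 7.2 | 7.0 | 41.2 |
| west | 40.0 | 7.4 | 6.8 | 37.8 |
| west | 60.0 | 10.4 | 9.3 | 35.8 |
| south | 5.00 | 2.3 | 0.7 | 46.0 |
| south | 15.0 | 6.7 | 4.1 | 43.7 |
| south | 30.0 | 6.6 | 7.5 | 42.6 |
| south | 40.0 | 6.9 | 6.3 | 41.4 |
| south | 60.0 | 8.9 | 8.7 | 38.7 |
| north | 12.0 | 5.8 | 6.3 | 44.2 |
| north | 25.0 | 8.6 | 8.2 | 38.2 |
| north | 40.0 | 12.0 | 9.9 | 34.2 |
| north | 50.0 | 13.4 | 11.8 | 32.1 |
| north | 60.0 | 13.4 | 14.8 | 33.2 |

(readings scatter by 1 percentage point)

- excess of left-handed product over right-handed product in the product at 2.5 min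
- excess of left-handed product over right-handed product in the product at 50 min
- part of the left-handed substrate and right-handed substrate charged together that has reacted at 50 min

- free catalyst is single-handed; left-handed substrate and right-handed substrate are mirror images of each other, charged as a racemate, each of them at the stated concentration
- reactions considered so far: partner + catalyst intermediate A -> free catalyst + left-handed product; free catalyst + right-handed substrate <-> catalyst intermediate B; free catalyst + left-handed substrate <-> catalyst intermediate A; partner + free catalyst -> spent catalyst; partner + catalyst intermediate B -> free catalyst + right-handed product; left-handed product <-> right-handed product; partner + protic impurity -> quenched reagent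
- an excess is the difference of the two amounts in percent of their sum
- an excess is below zero if the other one leads

**Main step.** Suppose partner only turns the two catalyst intermediates into product. This is a kinetic resolution, and the product excess then stays at E, the excess with which product is formed. Substrate loss keeps that record, since interconversion of the products leaves the substrates untouched. In the west and south readings at 60.0 min, the left-handed substrate supplies 68.4% of the product, so E reads 36.7%.

**Adding interconversion.** Let D be left-handed minus right-handed product. Formation adds to D in proportion to E and the product gain, while interconversion removes D with a time constant τ. Late on the two balance, so D equals E times gain times τ. From 30.0 min onward, the six west and south readings give a mean D of 0.3 percentage points. Product gains 4.5 points from there to 60.0 min. This gives 5.45 min for τ, the memory time, with which a product excess relaxes. With a scatter of 1 point per reading, it is a rough reading. Under steady gain, the excess at time t is E(τ/t)(1−exp(−t/τ)), which contains no catalyst term. At 2.5 min that is 29.5%, and at 50 min about 4.00%.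

**Remaining steps.** Partner is also consumed by protic impurity and free catalyst, and the late gain runs slower than the first 15.0 min. For this flask, west and south suggest 16.2% product at 50 min. The reckoning here therefore commits to that conversion and to a late excess of 1.85%.

**Forecast.** The forecast gives 33%, 4% and 16.5%, calling the late excess “a quasi-steady balance of formation and racemization”, and its late excess stands above the reckoning here.

**Result.** The flask gives 29.2%, 1.54% and 17.5%.

    partner + catalyst intermediate A → free catalyst + left-handed product (k = 0.160 M⁻¹ s⁻¹)
    free catalyst + right-handed substrate ⇌ catalyst intermediate B (K = 1.00 M⁻¹, k = 1.20 M⁻¹ s⁻¹)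
    free catalyst + left-handed substrate ⇌ catalyst intermediate A (K = 0.560 M⁻¹, k = 2.20 M⁻¹ s⁻¹)
    partner + free catalyst → spent catalyst (k = 5.20 × 10⁻⁴ M⁻¹ s⁻¹)
    partner + catalyst intermediate B → free catalyst + right-handed product (k = 0.0390 M⁻¹ s⁻¹)
    left-handed product ⇌ right-handed product (k = 0.00200 s⁻¹)
    partner + protic impurity → quenched reagent (k = 0.0260 M⁻¹ s⁻¹)

With the interconversion struck out, the excess at 50 min is 36.2%. The neighbour flask, charged with 0.0021 M free catalyst, meets the same catalyst-free expression with τ at 5.45 min, 29.5% at 2.5 min, and gives 29.4% there, on its way to a conversion of 6.13% at 50 min.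

The earlier runs and the new flask come from a simulation with constants of no real substance; noise was put on by code.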